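**Retrosynthetic overview**
- The target is a C2-symmetric (3R,4R)-3,4-disubstituted oxolane, so every operation after ring formation is run in both directions at once: O-debenzylation ⇐ double reagent-controlled ketone reduction (both carbinol centres) ⇐ (3R,4R)-3,4-diaroyloxolane.
- The diketone comes from a bis(N-methoxy-N-methylamide) and two equivalents of an aryllithium; the bis-amide comes from a bis(N-acylsultam).
- Key disconnection: both ring C–CH2 bonds of the oxolane (C3–C2 and C4–C5) are cut at once, giving the parent carbonyl ylide CH2=O(+)–CH2(−) and an (E)-butenedioyl (fumaroyl) unit bearing two identical camphor-derived sultams.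
- Enabling feature: a C2 axis runs through the ring oxygen and the midpoint of the C3–C4 bond; the oxygen is flanked by two unsubstituted CH2 groups, and C3 and C4 are trans and each carry an exocyclic carbon that can be a carbonyl. This is the retron of a 1,3-dipolar cycloaddition to a trans-disubstituted, doubly activated alkene.
- Ring order: the oxolane is the only ring made in the route; the arene rings and the auxiliary rings are bought.

Key step: step 4

Assumption: thermal (non-chelated) cycloadditions to N-enoyl bornane-10,2-sultams are taken to occur at the C(α)-si face for the (2S)-auxiliary, as in the uncatalysed Diels–Alder and nitrile oxide additions of this class; if the sense proves opposite, the (2R)-sultam would be used and nothing else changes.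

**Step 1**
Reactants: 1 4-bromo-2-methoxyphenol; 2 benzyl bromide
Product: 3 1-(benzyloxy)-4-bromo-2-methoxybenzene
Conditions: BnBr, K2CO3, DMF, rt
Reagents that add atoms: benzyl bromide (2), BrCc1ccccc1
Why: Williamson ether synthesis (SN2 O-alkylation of the phenoxide) should protect the phenol as a benzyl ether that survives organolithium, borane and fluoride conditions; no stereocentre is involved.

**Step 2**
Reactants: 4 (trimethylsilyl)methanol; 5 paraformaldehyde; 6 hydrogen chloride
Product: 7 [(chloromethoxy)methyl]trimethylsilane
Conditions: (CH2O)n, HCl (g), CH2Cl2, 0 °C; CaCl2; distillation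
Reagents that add atoms: paraformaldehyde (5), C=O; hydrogen chloride (6), Cl
Why: Acid-mediated chloromethylation of an alcohol (hemiformal, then oxocarbenium ion, then chloride capture) is the standard preparation of chloromethyl ethers and should give the silyl-substituted ylide precursor; no stereocentre is involved.

**Step 3**
Reactants: 8 fumaryl chloride; 9 (2S)-bornane-10,2-sultam
Product: 11 N,N'-fumaroylbis[(2S)-bornane-10,2-sultam], via sodium sultamide 10 (not isolated)
Conditions: NaH, toluene, rt; then 8, 0 °C → rt
Reagents that add atoms: (2S)-bornane-10,2-sultam (9), CC1(C)[C@H]2CC[C@@]13CS(=O)(=O)N[C@H]3C2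
Why: Double N-acylation of the pre-formed sodium sultamide by the diacid chloride should give the crystalline C2-symmetric dipolarophile with the E double bond retained; no new stereocentre is formed.

**Step 4**
Reactants: 11 N,N'-fumaroylbis[(2S)-bornane-10,2-sultam]; 7 [(chloromethoxy)methyl]trimethylsilane
Product: 13 (3R,4R)-3,4-bis{[(2S)-bornane-10,2-sultam-N-yl]carbonyl}oxolane, via carbonyl ylide 12 (not isolated)
Conditions: 7 (3 equiv), CsF (4 equiv), MeCN, rt
Reagents that add atoms: [(chloromethoxy)methyl]trimethylsilane (7), C[Si](C)(C)COCCl
Why: Fluoride attack at silicon of 7 triggers a 1,3-elimination of Me3SiF and chloride that releases the parent carbonyl ylide 12 (formaldehyde O-methylide), a 4π-electron 1,3-dipole that adds in a concerted suprafacial [3+2] fashion, HOMO(dipole)–LUMO(dipolarophile) controlled, across the doubly acyl-activated C=C of 11. The closest known reaction type is the fluoride-induced cycloaddition of this same silyl chloromethyl ether to fumarates and maleates, together with the thiocarbonyl ylide analogue on N-enoyl bornane-10,2-sultams. The oxolane is closed by an intermolecular 1,3-dipolar cycloaddition that forms both ring C–CH2 bonds (C3–C2 and C4–C5) in one event, the ring oxygen and both methylenes coming from the dipole. The trans relation of C3 and C4 is fixed by the E geometry of the dipolarophile (stereospecific suprafacial addition), and their absolute (3R,4R) configuration by the two (2S)-sultams, which in the s-cis enoyl conformer with C=O anti to the N–SO2 bond should expose the C(α)-si face of each olefinic carbon; because the C2 axis of 11 is perpendicular to the olefin plane, both auxiliaries screen the same π-face and reinforce each other. The step needs π-facial selectivity and chemoselectivity for C=C over the imide C=O groups: the first rests on the doubled auxiliary (the minor cycloadduct is a diastereomer and should be removable by crystallisation), the second on the strong LUMO lowering of the fumaroyl double bond.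

**Step 5**
Reactants: 13 (3R,4R)-3,4-bis{[(2S)-bornane-10,2-sultam-N-yl]carbonyl}oxolane; 14 N,O-dimethylhydroxylamine hydrochloride
Product: 15 (3R,4R)-N3,N4-dimethoxy-N3,N4-dimethyloxolane-3,4-dicarboxamide
Conditions: MeONHMe·HCl, AlMe3, CH2Cl2, 0 → 40 °C; then aq. HCl
Reagents that add atoms: N,O-dimethylhydroxylamine hydrochloride (14), CNOC.Cl
Why: Aluminium-amide-mediated transamidation of the activated N-acylsultams (Weinreb amide formation) should release the auxiliary for recovery under Lewis-acidic, non-basic conditions, so the two α-stereocentres are not enolised and keep their configuration.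

**Step 6**
Reactants: 15 (3R,4R)-N3,N4-dimethoxy-N3,N4-dimethyloxolane-3,4-dicarboxamide; 3 1-(benzyloxy)-4-bromo-2-methoxybenzene
Product: 17 (3R,4R)-oxolane-3,4-diylbis{[4-(benzyloxy)-3-methoxyphenyl]methanone}, via aryllithium 16 (not isolated)
Conditions: 3, n-BuLi, THF, −78 °C; then 15, −78 → −20 °C; then cold 1 M HCl
Reagents that add atoms: 1-(benzyloxy)-4-bromo-2-methoxybenzene (3), COc1cc(Br)ccc1OCc1ccccc1
Why: Weinreb ketone synthesis: bromine–lithium exchange gives the aryllithium, which adds once to each amide because the chelated tetrahedral intermediates are stable until acidic work-up; this should deliver both aryl ketones without over-addition and leave the ring stereocentres untouched.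

**Step 7**
Reactants: 17 (3R,4R)-oxolane-3,4-diylbis{[4-(benzyloxy)-3-methoxyphenyl]methanone}
Product: 18 (S,S)-[(3R,4R)-oxolane-3,4-diyl]bis{[4-(benzyloxy)-3-methoxyphenyl]methanol}
Conditions: (R)-2-methyl-CBS-oxazaborolidine (0.4 equiv), BH3·SMe2, THF, −20 °C; MeOH, then aq. work-up
Reagents that add atoms: none
Why: Corey–Bakshi–Shibata reduction with the (R)-oxazaborolidine should deliver hydride to the re face of each aryl ketone (aryl as the large group) to set both (S)-carbinol centres under reagent control, matched with the Felkin–Anh and β-alkoxy-chelate preference of the (3R,4R)-substrate, and the C2 symmetry makes the two reductions identical events.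

**Step 8**
Reactants: 18 (S,S)-[(3R,4R)-oxolane-3,4-diyl]bis{[4-(benzyloxy)-3-methoxyphenyl]methanol}
Product: 19 (S,S)-[(3R,4R)-oxolane-3,4-diyl]bis[(4-hydroxy-3-methoxyphenyl)methanol] (CNP0157038.3)
Conditions: H2 (1 atm), 10% Pd/C, EtOAc/EtOH, rt
Reagents that add atoms: none
Why: Catalytic hydrogenolysis of the two benzyl aryl ethers under neutral conditions should free both phenols while the secondary benzylic carbinols, which are cleaved more slowly, are kept; no stereocentre is touched.

**Compound list**
1 | 4-bromo-2-methoxyphenol | COc1cc(Br)ccc1O | starting material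
2 | benzyl bromide | BrCc1ccccc1 | starting material
3 | 1-(benzyloxy)-4-bromo-2-methoxybenzene | COc1cc(Br)ccc1OCc1ccccc1 | intermediate
4 | (trimethylsilyl)methanol | C[Si](C)(C)CO | starting material
5 | paraformaldehyde (formaldehyde unit) | C=O | starting material
6 | hydrogen chloride | Cl | starting material
7 | [(chloromethoxy)methyl]trimethylsilane | C[Si](C)(C)COCCl | intermediate
8 | fumaryl chloride | O=C(Cl)/C=C/C(Cl)=O | starting material
9 | (2S)-bornane-10,2-sultam [(1R)-(+)-2,10-camphorsultam] | CC1(C)[C@H]2CC[C@@]13CS(=O)(=O)N[C@H]3C2 | starting material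
10 | sodium salt of (2S)-bornane-10,2-sultam | [Na+].[N-]1[C@H]2C[C@@H]3CC[C@@]2(CS1(=O)=O)C3(C)C | intermediate
11 | N,N'-fumaroylbis[(2S)-bornane-10,2-sultam] | O=C(/C=C/C(=O)N1[C@H]2C[C@@H]3CC[C@@]2(CS1(=O)=O)C3(C)C)N1[C@H]2C[C@@H]3CC[C@@]2(CS1(=O)=O)C3(C)C | intermediate
12 | formaldehyde O-methylide (parent carbonyl ylide) | [CH2-][O+]=C | intermediate
13 | (3R,4R)-3,4-bis{[(2S)-bornane-10,2-sultam-N-yl]carbonyl}oxolane | O=C([C@H]1COC[C@@H]1C(=O)N1[C@H]2C[C@@H]3CC[C@@]2(CS1(=O)=O)C3(C)C)N1[C@H]2C[C@@H]3CC[C@@]2(CS1(=O)=O)C3(C)C | intermediate
14 | N,O-dimethylhydroxylamine hydrochloride | CNOC.Cl | starting material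
15 | (3R,4R)-N3,N4-dimethoxy-N3,N4-dimethyloxolane-3,4-dicarboxamide | CON(C)C(=O)[C@H]1COC[C@@H]1C(=O)N(C)OC | intermediate
16 | [4-(benzyloxy)-3-methoxyphenyl]lithium | [Li]c1ccc(OCc2ccccc2)c(OC)c1 | intermediate
17 | (3R,4R)-oxolane-3,4-diylbis{[4-(benzyloxy)-3-methoxyphenyl]methanone} | COc1cc(C(=O)[C@H]2COC[C@@H]2C(=O)c2ccc(OCc3ccccc3)c(OC)c2)ccc1OCc1ccccc1 | intermediate
18 | (S,S)-[(3R,4R)-oxolane-3,4-diyl]bis{[4-(benzyloxy)-3-methoxyphenyl]methanol} | COc1cc([C@@H](O)[C@H]2COC[C@@H]2[C@H](O)c2ccc(OCc3ccccc3)c(OC)c2)ccc1OCc1ccccc1 | intermediate
19 | (S,S)-[(3R,4R)-oxolane-3,4-diyl]bis[(4-hydroxy-3-methoxyphenyl)methanol] | COc1cc([C@@H](O)[C@H]2COC[C@@H]2[C@H](O)c2ccc(O)c(OC)c2)ccc1O | target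

**Step count and risks**

Total steps: 8. Longest linear sequence: 6 steps (steps 3 to 8, from fumaryl chloride and the sultam); steps 1 and 2 prepare the aryl bromide and the ylide precursor.

The three steps most likely to fail:

Step 4. The auxiliaries may discriminate the two π-faces too weakly, or the ylide may oligomerise before the hindered bis-imide traps it. The fallback keeps the ring-forming cycloaddition but moves the stereocontrol into a separate catalytic desymmetrisation. It sets out from 7 and commercial maleic anhydride: the same CsF-triggered cycloaddition should give the meso compound cis-tetrahydrofuran-3,4-dicarboxylic anhydride F1. Cinchona-alkaloid-mediated methanolysis (quinidine or quinine, whichever pseudo-enantiomer delivers the isomer drawn; MeOH, toluene, low temperature) would open it to the hemiester (3R,4S)-4-(methoxycarbonyl)oxolane-3-carboxylic acid F2. Epimerisation of the ester-bearing carbon with NaOMe in MeOH (the carboxylate-bearing carbon stays fixed) should give the trans hemiester (3R,4R)-4-(methoxycarbonyl)oxolane-3-carboxylic acid F3. Saponification with LiOH gives (3R,4R)-oxolane-3,4-dicarboxylic acid F4, and double amide coupling with 14 (carbonyldiimidazole, then the amine salt and base) comes back to the route at 15.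

Step 6. The aryllithium may deprotonate the amide α-positions (epimerisation through the enolate, or ring opening by β-alkoxide elimination), or the reaction may stall after the first addition. The fallback sets out from 13 and replaces the basic organolithium by a non-basic acylative cross-coupling. LiOH/H2O2 in THF/water would cleave the auxiliaries to give (3R,4R)-oxolane-3,4-dicarboxylic acid F4, and oxalyl chloride with catalytic DMF would convert it to (3R,4R)-oxolane-3,4-dicarbonyl dichloride F5. The aryllithium 16 is transmetalated with ZnCl2 to [4-(benzyloxy)-3-methoxyphenyl]zinc chloride F6, and a Pd(PPh3)4-catalysed Negishi acylation of F5 with F6 in THF comes back to the route at 17.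

Step 8. Hydrogenolysis of the electron-rich benzylic C–OH bonds may compete with benzyl ether cleavage. The fallback sets out from 17 and reverses the order of the last two operations. Hydrogenolysis at the diketone stage (H2, 10% Pd/C, EtOAc), where no benzylic alcohol is present, should give (3R,4R)-oxolane-3,4-diylbis[(4-hydroxy-3-methoxyphenyl)methanone] F7. Reduction with (R)-2-methyl-CBS-oxazaborolidine and excess BH3·SMe2 (the phenols are capped in the flask as aryloxyboranes and freed on work-up) then comes back to the route at 19.

**Further compounds**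
F1 | step 4 | cis-tetrahydrofuran-3,4-dicarboxylic anhydride [(3aR,6aS)-tetrahydro-1H,3H-furo[3,4-c]furan-1,3-dione, meso] | O=C1OC(=O)[C@H]2COC[C@@H]12
F2 | step 4 | (3R,4S)-4-(methoxycarbonyl)oxolane-3-carboxylic acid | OC(=O)[C@H]1COC[C@H]1C(=O)OC
F3 | step 4 | (3R,4R)-4-(methoxycarbonyl)oxolane-3-carboxylic acid | OC(=O)[C@H]1COC[C@@H]1C(=O)OC
F4 | step 4 | (3R,4R)-oxolane-3,4-dicarboxylic acid | OC(=O)[C@H]1COC[C@@H]1C(O)=O
F5 | step 6 | (3R,4R)-oxolane-3,4-dicarbonyl dichloride | O=C(Cl)[C@H]1COC[C@@H]1C(Cl)=O
F6 | step 6 | [4-(benzyloxy)-3-methoxyphenyl]zinc chloride | COc1cc([Zn]Cl)ccc1OCc1ccccc1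
F7 | step 8 | (3R,4R)-oxolane-3,4-diylbis[(4-hydroxy-3-methoxyphenyl)methanone] | COc1cc(C(=O)[C@H]2COC[C@@H]2C(=O)c2ccc(O)c(OC)c2)ccc1O
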